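**Plan**

- Retrosynthesis: C11=C12 and C11'=C12' are cut first (double Wittig: central C10 trienedial plus two identical C15 phosphonium salts). Then C9–C10 (vinyl addition) and C7=C8 (Wittig) lead back to (S)-α-cyclocitral, then the ring bond C5–C6 is cut, and last C1–C2 of the acyclic ynal.
- Enabling feature: in each ε ring, C6 is the α-carbon of the C7 carbonyl and C5 carries methyl C18 on the C4=C5 double bond. Ring C1–C6 with C7 at the aldehyde level is therefore an isomer of 3,3-dimethyloct-6-ynal, whose aldehyde α-carbon can add 6-endo to its methyl-capped alkyne.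
- Forward: a C5 homopropargyl unit and prenal give the C10 ynal; the six-membered ring closes at C5–C6 (the only ring-forming event); the chain grows C10 → C13 → C15; two C15 units are joined to the C10 dial and the polyene is equilibrated to all-E.
- Stereochemistry: C6 is set once, by the chiral secondary amine in the ring closure, and both C6 and C6' derive from that one aldehyde. Chain geometry comes from E-selective Wittig chemistry and a final thermal isomerisation.

Key step: step 3

Remark: carotenoid numbering (C1–C6 ring, C7–C15 chain) is used for ring and chain atoms throughout.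

Assumption: the amine should direct the alkyne to the enamine face remote from its diphenyl(silyloxy)methyl group, as in its intermolecular reactions; if the closure favours the other face, the (S)-amine is used in its place.

**Route**

Step 1
Reactants: 1 pent-3-yn-1-ol
Product: 2 5-bromopent-2-yne
Conditions: CBr4, PPh3, CH2Cl2, 0 °C → rt; pentane trituration, distillation
Reagents that add atoms: carbon tetrabromide, BrC(Br)(Br)Br
Why: Appel reaction, in which the primary alcohol is displaced by bromide through its alkoxyphosphonium salt under neutral conditions that leave the internal alkyne untouched.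

Step 2
Reactants: 2 5-bromopent-2-yne; 3 3-methylbut-2-enal
Product: 6 3,3-dimethyloct-6-ynal, via pent-3-yn-1-ylmagnesium bromide 4 (not isolated), via trimethylsilyl enol ether 5 (not isolated)
Conditions: Mg, THF, 25–40 °C; then CuBr·SMe2 (5 mol %), Me3SiCl, HMPA, 3, THF, −78 °C; then 1 M HCl, 0 °C
Reagents that add atoms: magnesium, [Mg] (retained only in 4); chlorotrimethylsilane, C[Si](C)(C)Cl (retained only in 5)
Why: Magnesium insertion gives the homopropargylic Grignard reagent, and its copper-catalysed, chlorosilane-accelerated conjugate addition to the β,β-disubstituted enal builds the quaternary C1 and traps the enolate as silyl enol ether 5, which dilute acid hydrolyses to the aldehyde.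

Step 3
Reactants: 6 3,3-dimethyloct-6-ynal
Product: 7 (1S)-2,6,6-trimethylcyclohex-2-ene-1-carbaldehyde ((S)-α-cyclocitral)
Conditions: (R)-α,α-diphenylprolinol trimethylsilyl ether (20 mol %), [(tBuXPhos)Au(NCMe)]SbF6 (5 mol %), PhCO2H (20 mol %), toluene, 25–40 °C; filtration through deactivated silica, used at once
Reagents that add atoms: none
Why: Proposed new method: the amine condenses with the unhindered CH2–CHO unit to the E-enamine, whose β-carbon (C6) adds anti to the C4≡C5 alkyne bound to the cationic monovalent gold complex, after which protodeauration of the C4 vinylgold and hydrolysis of the iminium ion return both catalysts and release 7. The closest known reaction types are the amine/gold and amine/copper co-catalysed α-carbocyclisation of formyl alkynes (5-exo-dig onto terminal alkynes, also with diarylprolinol silyl ethers and Ph3PAuNTf2) and the gold-catalysed 6-endo-dig closure of silyl enol ethers onto alkynes under bulky biarylphosphine ligands; their combination on an internal alkyne with the amine as sole source of asymmetry is untested. The one ring closes 6-endo-dig, C6 attacking the methyl-bearing C5 so that C4=C5 is endocyclic exactly where the target has it. The C6 stereocentre is controlled by the amine: its diphenyl(silyloxy)methyl group shields one face of the s-trans E-enamine and the tethered alkyne should reach the open face, which for the (R)-amine corresponds to (S)-7 by analogy with the sense of its conjugate additions. The step needs 6-endo over 5-exo selectivity, for which the methyl cap (5-exo attack at C4 would build a crowded exocyclic ethylidene beside C6) and the bulky tBuXPhos ligand are relied on; it also needs the product to resist re-enamination, which its α-branch between quaternary C1 and the trisubstituted alkene should ensure, so that configuration and the deconjugated double bond are kept.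

Step 4
Reactants: 7 (S)-α-cyclocitral; 8 1-(triphenylphosphoranylidene)propan-2-one
Product: 9 (3E)-4-[(1S)-2,6,6-trimethylcyclohex-2-en-1-yl]but-3-en-2-one ((S)-α-ionone)
Conditions: 8 (1.5 equiv), toluene, 80–90 °C, N2
Reagents that add atoms: 1-(triphenylphosphoranylidene)propan-2-one, CC(=O)C=P(c1ccccc1)(c1ccccc1)c1ccccc1
Why: Wittig olefination with a stabilised, salt-free ylide should form C7=C8 with E geometry, the ylide being too weak a base to enolise the aldehyde, so C6 and the C4=C5 position are expected to be retained.

Step 5
Reactants: 9 (S)-α-ionone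
Product: 10 (1E)-3-methyl-1-[(1S)-2,6,6-trimethylcyclohex-2-en-1-yl]penta-1,4-dien-3-ol (vinyl-α-ionol, both C9 epimers)
Conditions: CH2=CHMgBr, THF, −20 → 0 °C; aq. NH4Cl
Reagents that add atoms: vinylmagnesium bromide, C=C[Mg]Br
Why: Grignard 1,2-addition to the enone carbonyl, as is usual for ionones, forms C9–C10 at low temperature, where γ-deprotonation at C6 is not expected to compete; the new carbinol centre is formed without control and is erased in the next step.

Step 6
Reactants: 10 vinyl-α-ionol
Product: 11 [(2E,4E)-3-methyl-5-[(1S)-2,6,6-trimethylcyclohex-2-en-1-yl]penta-2,4-dien-1-yl]triphenylphosphonium bromide (C15 salt, minor 2Z isomer tolerated)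
Conditions: Ph3P·HBr, MeOH, rt
Reagents that add atoms: triphenylphosphine hydrobromide, [Br-].c1ccc(cc1)[PH+](c1ccccc1)c1ccccc1
Why: Acid-mediated allylic transposition (SN1-type phosphonium salt formation): the tertiary bis-allylic alcohol ionises to a pentadienyl cation that triphenylphosphine captures at the primary terminus to give the conjugated dienyl salt, leaving C6 untouched.

Step 7
Reactants: 11 C15 phosphonium bromide (2.1 equiv); 12 (2E,4E,6E)-2,7-dimethylocta-2,4,6-trienedial
Product: 15 (6S,6'S)-ε,ε-carotene (11Z/11'Z-containing isomer mixture), via C15 phosphorane 13 (not isolated), via C25 apo-aldehyde 14 (not isolated)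
Conditions: NaOMe, MeOH/CH2Cl2, 0 °C → rt, N2, dark
Reagents that add atoms: none
Why: Twofold Wittig olefination of the semi-stabilised allylic ylide with the dial forms C11=C12 and C11'=C12' as E/Z mixtures, methoxide being far too weak a base to remove the doubly allylic C6–H.

Step 8
Reactants: 15 ε,ε-carotene isomer mixture
Product: 16 (6S,6'S)-ε,ε-carotene (all-E)
Conditions: n-heptane, reflux, N2, dark; crystallisation from CH2Cl2/MeOH
Reagents that add atoms: none
Why: Thermal Z→E isomerisation of the unhindered Z double bonds of the polyene should converge the mixture on the least soluble all-E isomer, and crystallisation should also remove the meso (6R,6'S) diastereomer into which any minor (R)-unit is mostly diverted.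

**Compound list**

1 | pent-3-yn-1-ol | CC#CCCO | starting material
2 | 5-bromopent-2-yne | CC#CCCBr | intermediate
3 | 3-methylbut-2-enal | CC(C)=CC=O | starting material
4 | pent-3-yn-1-ylmagnesium bromide | CC#CCC[Mg]Br | intermediate (not isolated)
5 | trimethyl[(3,3-dimethyloct-1-en-6-yn-1-yl)oxy]silane (mainly E) | CC#CCCC(C)(C)/C=C/O[Si](C)(C)C | intermediate (not isolated)
6 | 3,3-dimethyloct-6-ynal | CC#CCCC(C)(C)CC=O | intermediate
7 | (1S)-2,6,6-trimethylcyclohex-2-ene-1-carbaldehyde ((S)-α-cyclocitral) | CC1=CCCC(C)(C)[C@@H]1C=O | intermediate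
8 | 1-(triphenylphosphoranylidene)propan-2-one | CC(=O)C=P(c1ccccc1)(c1ccccc1)c1ccccc1 | starting material
9 | (3E)-4-[(1S)-2,6,6-trimethylcyclohex-2-en-1-yl]but-3-en-2-one ((S)-α-ionone) | CC1=CCCC(C)(C)[C@@H]1/C=C/C(C)=O | intermediate
10 | (1E)-3-methyl-1-[(1S)-2,6,6-trimethylcyclohex-2-en-1-yl]penta-1,4-dien-3-ol (both C9 epimers) | CC1=CCCC(C)(C)[C@@H]1/C=C/C(C)(O)C=C | intermediate
11 | [(2E,4E)-3-methyl-5-[(1S)-2,6,6-trimethylcyclohex-2-en-1-yl]penta-2,4-dien-1-yl]triphenylphosphonium bromide | CC1=CCCC(C)(C)[C@@H]1/C=C/C(C)=C/C[P+](c1ccccc1)(c1ccccc1)c1ccccc1.[Br-] | intermediate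
12 | (2E,4E,6E)-2,7-dimethylocta-2,4,6-trienedial | O=C/C(C)=C/C=C/C=C(C)/C=O | starting material
13 | [(2E,4E)-3-methyl-5-[(1S)-2,6,6-trimethylcyclohex-2-en-1-yl]penta-2,4-dien-1-ylidene]triphenylphosphorane | CC1=CCCC(C)(C)[C@@H]1/C=C/C(C)=C/C=P(c1ccccc1)(c1ccccc1)c1ccccc1 | intermediate (not isolated)
14 | (6S)-12'-apo-ε-caroten-12'-al (11E/11Z) | CC1=CCCC(C)(C)[C@@H]1/C=C/C(C)=C/C=CC(/C)=C/C=C/C=C(C)/C=O | intermediate (not isolated)
15 | (6S,6'S)-ε,ε-carotene, mixture of 11/11' E and Z isomers | CC1=CCCC(C)(C)[C@@H]1/C=C/C(C)=C/C=CC(/C)=C/C=C/C=C(\C)C=C/C=C(C)/C=C/[C@@H]1C(C)=CCCC1(C)C | intermediate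
16 | (6S,6'S)-ε,ε-carotene (all-E) | CC1=CCCC(C)(C)[C@@H]1/C=C/C(C)=C/C=C/C(C)=C/C=C/C=C(C)/C=C/C=C(C)/C=C/[C@@H]1C(C)=CCCC1(C)C | target

**Step count**

Total steps: 8. Longest linear sequence: 8 steps (1 → 16); compounds 3, 8 and 12 enter as purchased materials.

**Steps most likely to fail**

1. Step 3 (proposed new method). Possible failures are closure in the 5-exo-dig mode at C4, deactivation of the gold centre by the amine, poor facial selectivity at C6, or loss of configuration through re-formation of an enamine from the product.

   The fallback sets out from 6 and returns at 9. Aldehyde 6 is O-silylated (TIPSOTf, Et3N, CH2Cl2, 0 °C) to triisopropyl[(3,3-dimethyloct-1-en-6-yn-1-yl)oxy]silane F1. F1 is closed by the established gold-catalysed 6-endo-dig carbocyclisation of silyl enol ethers onto alkynes ([(tBuXPhos)Au(NCMe)]SbF6, CH2Cl2/MeOH, rt) to racemic α-cyclocitral F2. Wittig reaction of F2 with 8 as in step 4 gives racemic α-ionone F3, which is resolved by preparative chromatography on a cellulose tris(3,5-dimethylphenylcarbamate) phase. The (S)-enantiomer is 9, and (R)-α-ionone F4 is set aside. This replaces the catalytic enamine by a stoichiometric silyl enol ether nucleophile and replaces catalyst control by resolution.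

2. Step 2. Possible failures are 1,2-addition to the enal carbonyl instead of conjugate addition, or Wurtz-type coupling during formation of the homopropargylic Grignard reagent.

   The fallback sets out from 2 and returns at 6, with neither a Grignard reagent nor a conjugate addition. Lithiated isobutyronitrile (LDA, THF, −78 °C → rt) is alkylated with 2 to give 2,2-dimethylhept-5-ynenitrile F5. DIBAL-H (toluene, −78 °C; aqueous acid) reduces F5 to 2,2-dimethylhept-5-ynal F6. Wittig homologation with Ph3P=CHOMe (from the phosphonium chloride and KOtBu, THF) gives 1-methoxy-3,3-dimethyloct-1-en-6-yne F7. Mild acid hydrolysis of F7 (aq. HCl, THF) gives 6.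

3. Step 4. Olefination of the hindered α-branched aldehyde may be slow at the temperature needed, giving time for migration of the ring double bond into conjugation and for loss of configuration at C6.

   The fallback sets out from 7 and returns at 9. Prop-1-ynylmagnesium bromide (THF, −78 °C) adds to 7 to give 1-[(1S)-2,6,6-trimethylcyclohex-2-en-1-yl]but-2-yn-1-ol F8. Meyer–Schuster rearrangement of F8 (MoO2(acac)2, Ph3PAuCl, AgOTf, each catalytic, toluene, rt) should give the E-enone 9 without any basic or hot olefination step.

**Further compounds**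

F1 | step 3 | triisopropyl[(3,3-dimethyloct-1-en-6-yn-1-yl)oxy]silane (E/Z) | CC#CCCC(C)(C)C=CO[Si](C(C)C)(C(C)C)C(C)C
F2 | step 3 | racemic 2,6,6-trimethylcyclohex-2-ene-1-carbaldehyde (racemic α-cyclocitral) | CC1=CCCC(C)(C)C1C=O
F3 | step 3 | racemic (3E)-4-(2,6,6-trimethylcyclohex-2-en-1-yl)but-3-en-2-one (racemic α-ionone) | CC1=CCCC(C)(C)C1/C=C/C(C)=O
F4 | step 3 | (3E)-4-[(1R)-2,6,6-trimethylcyclohex-2-en-1-yl]but-3-en-2-one ((R)-α-ionone) | CC1=CCCC(C)(C)[C@H]1/C=C/C(C)=O
F5 | step 2 | 2,2-dimethylhept-5-ynenitrile | CC#CCCC(C)(C)C#N
F6 | step 2 | 2,2-dimethylhept-5-ynal | CC#CCCC(C)(C)C=O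
F7 | step 2 | 1-methoxy-3,3-dimethyloct-1-en-6-yne (E/Z) | CC#CCCC(C)(C)C=COC
F8 | step 4 | 1-[(1S)-2,6,6-trimethylcyclohex-2-en-1-yl]but-2-yn-1-ol (both carbinol epimers) | CC#CC(O)[C@@H]1C(C)=CCCC1(C)C
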